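**Direct plan (as a thought)**
A direct plan would take the cyclopentane from the chiral pool, make the dearomatised ring from phloroglucinol, and join the two at ring carbon C4.
Limonene 1,2-oxide A1 would be cleaved and oxidised to keto acid A2, closed by aldol-lactonisation to β-lactone A3, and reduced and re-oxidised to β-hydroxy aldehyde A4.
A4 would then be coupled with gem-diprenyl trione A5 by reductive Knoevenagel alkylation.
Weak point: the oxidation-level shuffle from the cleavage product of A1 up to acid A2 and, after ring closure, down and up again to aldehyde A4 would spend four operations that add no skeletal bond.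
Weak point: the aldol-lactonisation of A2 to A3 would close the ring at high dilution and set two stereocentres on substrate control from one existing centre alone.
Weak point: the final union with A5 would spend both finished halves on A4, a β-hydroxy aldehyde prone to retro-aldol cleavage, dehydration and epimerisation.

**Plan of the new route**
Locants: unprimed = six-membered ring as in the name of the target; C1', C2', C5' = cyclopentane carbons bearing the bridge CH2, the carbinol and the isopropenyl group.
Cuts, in order: C2'–CH3; bridge CH2–C1'; C5'–isopropenyl; C4–CH2; both C6–prenyl bonds; C2–acyl.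
Feature used: C4 lies between the enolised carbonyls C3–O and C5–O, so C4=CH2 with O=C5 is a 1-oxadiene (an o-quinone methide), and C1'=C2'(O) of the cyclopentane is its enol-ether partner.
Ring order: phloroglucinol is dearomatised first, the cyclopentane enters as a cyclopentenone-derived silyl enol ether, and the only ring that arises is a dihydropyran made and cleaved in step 5; no carbocycle is closed.
C5' is set by a catalyst, C1' by anti addition (and is the stable epimer), C2' by methyl addition anti to the arm; the carbinol oxygen is the enone oxygen throughout.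
Hence there is no oxidation-level shuffle, no stereo-determining carbocyclisation and no β-hydroxy aldehyde.

Key step: step 5

Assumption: the β-triketone compounds are drawn in the dienol tautomer used for the target; they will be tautomer mixtures, and Mannich base 13 will exist as an inner salt.

**Step 1**
Reactants: 1 cyclopent-2-en-1-one; 2 isopropenylmagnesium bromide (prop-1-en-2-ylmagnesium bromide)
Product: 5 triethyl{[(3R)-3-(prop-1-en-2-yl)cyclopent-1-en-1-yl]oxy}silane, via isopropenyltitanium triisopropoxide 3 (not isolated), via titanium enolate 4 (not isolated)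
Conditions: 2, ClTi(OiPr)3, THF, −78 → 0 °C; then 1, [Rh(OH)(L)]2 (1.5 mol%; L = (R)-2,2'-bis(diphenylphosphino)-1,1'-binaphthyl), THF, 20 °C; then LiOiPr, Et3SiCl, 20 °C
Reagents that add atoms: chlorotriethylsilane (CC[Si](Cl)(CC)CC)
Why: Rhodium-catalysed asymmetric 1,4-addition (Hayashi–Miyaura type) run with an organotitanium reagent under aprotic conditions, so that the enolate survives and is O-silylated with its double bond fixed between C1 and C2, towards the new centre, a regiochemistry that enolisation of the ketone would not give; the ligand-bound monovalent rhodium alkenyl species adds to one face of the enone, and the R ligand is chosen to give the R centre by analogy with aryl transfer.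

**Step 2**
Reactants: 6 phloroglucinol; 7 isobutyryl chloride
Product: 8 phlorisobutyrophenone (2-methyl-1-(2,4,6-trihydroxyphenyl)propan-1-one)
Conditions: AlCl3 (3 equiv), PhNO2/CH2Cl2, 0 °C → rt
Reagents that add atoms: none
Why: Friedel–Crafts C-acylation of the electron-rich arene, which should stop at the mono-ketone because the acyl group deactivates the ring; no stereocentre is formed.

**Step 3**
Reactants: 8 phlorisobutyrophenone; 9 prenyl bromide (2.1 equiv)
Product: 11 3,5-dihydroxy-6,6-bis(3-methylbut-2-en-1-yl)-2-(2-methylpropanoyl)cyclohexa-2,4-dien-1-one, via 3-prenylphlorisobutyrophenone 10 (not isolated)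
Conditions: KOH (10% aq.), 0 °C → rt; acidify; extract product into aq. NaHCO3, re-acidify
Reagents that add atoms: none
Why: Alkylative dearomatisation by double C-prenylation: the phenoxide is prenylated at carbon to give 10 and a second C-alkylation at the same carbon gives the gem-diprenyl dienone, a vinylogous acid that bicarbonate extraction should separate from the less acidic aromatic 3,5-diprenyl isomer; the step is run early on cheap material and forms no stereocentre.

**Step 4**
Reactants: 11 3,5-dihydroxy-6,6-bis(3-methylbut-2-en-1-yl)-2-(2-methylpropanoyl)cyclohexa-2,4-dien-1-one (gem-diprenyl trione); 12 dimethyl(methylidene)ammonium iodide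
Product: 13 4-[(dimethylamino)methyl]-3,5-dihydroxy-6,6-bis(3-methylbut-2-en-1-yl)-2-(2-methylpropanoyl)cyclohexa-2,4-dien-1-one
Conditions: iPr2NEt (1.0 equiv), CH2Cl2, 0 °C → rt
Reagents that add atoms: none
Why: Mannich reaction at C4, the only C–H position of the enolised trione, with the preformed iminium salt; the product stores the bridge carbon at its final oxidation level as a stable precursor of the methylidene trione.

**Step 5**
Reactants: 13 4-[(dimethylamino)methyl]-3,5-dihydroxy-6,6-bis(3-methylbut-2-en-1-yl)-2-(2-methylpropanoyl)cyclohexa-2,4-dien-1-one (Mannich base); 5 triethyl{[(3R)-3-(prop-1-en-2-yl)cyclopent-1-en-1-yl]oxy}silane (1.3 equiv)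
Product: 16 3,5-dihydroxy-6,6-bis(3-methylbut-2-en-1-yl)-2-(2-methylpropanoyl)-4-{[(1S,5R)-2-oxo-5-(prop-1-en-2-yl)cyclopentyl]methyl}cyclohexa-2,4-dien-1-one, via methylidene trione 14 (not isolated), via silyl ketal cycloadduct 15 (not isolated)
Conditions: 1,4-dioxane, 90 °C, N2 stream; then Bu4NF/AcOH (1:1), THF, 0 °C
Reagents that add atoms: none
Why: Heating should release dimethylamine from inner salt 13 to give methylidene trione 14, whose O=C5–C4=CH2 unit is an electron-poor 1-oxadiene that the electron-rich enol ether 5 traps in an inverse-electron-demand oxa-Diels–Alder reaction (closest known types: o-quinone methide cycloadditions of enol ethers and the Knoevenagel/hetero-Diels–Alder sequence of 1,3-diones). The dihydropyran is closed by this asynchronous (4+2) mode, the bridge CH2 bonding to the nucleophilic β-carbon C1' and the carbonyl oxygen to the silyloxy carbon C2', so the regiochemistry is that of a Mukaiyama–Michael addition and a stepwise course would give the same product. The new centre C1' is controlled by the neighbouring C5' isopropenyl group: the diene adds to the enol-ether face anti to it, which places the arm trans to isopropenyl, and the cis ring fusion of 15 follows from the suprafacial addition. The step needs chemoselectivity for the enol ether over the isopropenyl and prenyl alkenes and over self-condensation of 14; the far higher nucleophilicity of a silyl enol ether and the absence of free trione 11 (all of it is stored as 13) should secure this. Buffered fluoride then cleaves the O-silyl ketal, which collapses to the cyclopentanone and the trione enol, so the temporary ring and the ketal centre vanish and C1', now alpha to a ketone, rests in its more stable trans configuration.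

**Step 6**
Reactants: 16 3,5-dihydroxy-6,6-bis(3-methylbut-2-en-1-yl)-2-(2-methylpropanoyl)-4-{[(1S,5R)-2-oxo-5-(prop-1-en-2-yl)cyclopentyl]methyl}cyclohexa-2,4-dien-1-one (ketone); 17 methylmagnesium chloride
Product: 18 CNP0290578.2, 3,5-dihydroxy-4-{[(1S,2R,5R)-2-hydroxy-2-methyl-5-(prop-1-en-2-yl)cyclopentyl]methyl}-6,6-bis(3-methylbut-2-en-1-yl)-2-(2-methylpropanoyl)cyclohexa-2,4-dien-1-one
Conditions: MeMgCl (6 equiv), LaCl3·2LiCl (1 equiv), THF, −40 → 0 °C; aq. NH4Cl (no strong acid)
Reagents that add atoms: none
Why: Lanthanum-assisted Grignard 1,2-addition: the first two equivalents turn the acidic trione into its unreactive dienolate, the lanthanum salt suppresses enolisation of the ketone, and methyl should add to the carbonyl face anti to the C1' arm (the usual sense for trans-2,3-disubstituted cyclopentanones), which puts the hydroxyl cis to the arm and sets C2' as R.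

**Compound list**
1 | cyclopent-2-en-1-one | O=C1C=CCC1 | starting material
2 | isopropenylmagnesium bromide (prop-1-en-2-ylmagnesium bromide) | C=C(C)[Mg]Br | starting material
3 | tri(propan-2-yloxy)(prop-1-en-2-yl)titanium (isopropenyltitanium triisopropoxide) | C=C(C)[Ti](OC(C)C)(OC(C)C)OC(C)C | intermediate
4 | tri(propan-2-yloxy){[(3R)-3-(prop-1-en-2-yl)cyclopent-1-en-1-yl]oxy}titanium (titanium enolate) | C=C(C)[C@@H]1CCC(O[Ti](OC(C)C)(OC(C)C)OC(C)C)=C1 | intermediate
5 | triethyl{[(3R)-3-(prop-1-en-2-yl)cyclopent-1-en-1-yl]oxy}silane | C=C(C)[C@@H]1CCC(O[Si](CC)(CC)CC)=C1 | intermediate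
6 | phloroglucinol (benzene-1,3,5-triol) | Oc1cc(O)cc(O)c1 | starting material
7 | isobutyryl chloride (2-methylpropanoyl chloride) | CC(C)C(=O)Cl | starting material
8 | phlorisobutyrophenone, 2-methyl-1-(2,4,6-trihydroxyphenyl)propan-1-one | CC(C)C(=O)c1c(O)cc(O)cc1O | intermediate
9 | prenyl bromide (1-bromo-3-methylbut-2-ene) | CC(C)=CCBr | starting material
10 | 3-prenylphlorisobutyrophenone, 2-methyl-1-[2,4,6-trihydroxy-3-(3-methylbut-2-en-1-yl)phenyl]propan-1-one | CC(C)C(=O)c1c(O)cc(O)c(CC=C(C)C)c1O | intermediate
11 | 3,5-dihydroxy-6,6-bis(3-methylbut-2-en-1-yl)-2-(2-methylpropanoyl)cyclohexa-2,4-dien-1-one | CC(C)C(=O)C1=C(O)C=C(O)C(CC=C(C)C)(CC=C(C)C)C1=O | intermediate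
12 | dimethyl(methylidene)ammonium iodide | C[N+](C)=C.[I-] | starting material
13 | 4-[(dimethylamino)methyl]-3,5-dihydroxy-6,6-bis(3-methylbut-2-en-1-yl)-2-(2-methylpropanoyl)cyclohexa-2,4-dien-1-one (Mannich base, inner salt) | CN(C)CC1=C(O)C(CC=C(C)C)(CC=C(C)C)C(=O)C(C(=O)C(C)C)=C1O | intermediate
14 | 3-hydroxy-4-methylidene-6,6-bis(3-methylbut-2-en-1-yl)-2-(2-methylpropanoyl)cyclohex-2-ene-1,5-dione (methylidene trione, o-quinone methide) | C=C1C(=O)C(CC=C(C)C)(CC=C(C)C)C(=O)C(C(=O)C(C)C)=C1O | intermediate
15 | (1R,3aS,9aS)-8-hydroxy-5,5-bis(3-methylbut-2-en-1-yl)-7-(2-methylpropanoyl)-1-(prop-1-en-2-yl)-3a-[(triethylsilyl)oxy]-1,2,3,3a,9,9a-hexahydrocyclopenta[b]chromen-6(5H)-one (cis-fused silyl ketal; isopropenyl trans to C9) | C=C(C)[C@@H]1CC[C@@]2(O[Si](CC)(CC)CC)OC3=C(C[C@@H]12)C(O)=C(C(=O)C(C)C)C(=O)C3(CC=C(C)C)CC=C(C)C | intermediate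
16 | 3,5-dihydroxy-6,6-bis(3-methylbut-2-en-1-yl)-2-(2-methylpropanoyl)-4-{[(1S,5R)-2-oxo-5-(prop-1-en-2-yl)cyclopentyl]methyl}cyclohexa-2,4-dien-1-one | C=C(C)[C@@H]1CCC(=O)[C@H]1CC1=C(O)C(CC=C(C)C)(CC=C(C)C)C(=O)C(C(=O)C(C)C)=C1O | intermediate
17 | methylmagnesium chloride | C[Mg]Cl | starting material
18 | CNP0290578.2, 3,5-dihydroxy-4-{[(1S,2R,5R)-2-hydroxy-2-methyl-5-(prop-1-en-2-yl)cyclopentyl]methyl}-6,6-bis(3-methylbut-2-en-1-yl)-2-(2-methylpropanoyl)cyclohexa-2,4-dien-1-one | C=C(C)[C@@H]1CC[C@@](C)(O)[C@H]1CC1=C(O)C(CC=C(C)C)(CC=C(C)C)C(=O)C(C(=O)C(C)C)=C1O | target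

**Step count**
Total: 6 steps. Longest linear sequence: 5 steps (6 → 8 → 11 → 13 → 16 → 18; steps 2, 3, 4, 5, 6).

**Steps most likely to fail**

1. Step 5. The methylidene trione may be lost to self-condensation or to cycloaddition with the isopropenyl and prenyl alkenes, or the enol ether may be protodesilylated by the ammonium inner salt before it is trapped. The fallback reverses the polarity of the union; it sets out from 5 and comes back at 16. Enol ether 5 would undergo a regiospecific Mannich reaction with dimethyl(methylidene)ammonium iodide 12 (CH2Cl2, rt) to give (2R,3R)-2-[(dimethylamino)methyl]-3-(prop-1-en-2-yl)cyclopentan-1-one F1. MeI would quaternise it to N,N,N-trimethyl-1-[(1R,5R)-2-oxo-5-(prop-1-en-2-yl)cyclopentyl]methanaminium iodide F2, and aqueous NaHCO3 would eliminate trimethylamine to give (3S)-2-methylidene-3-(prop-1-en-2-yl)cyclopentan-1-one F3. Trione 11 (cat. Et3N, CH2Cl2, 0 °C) would then add to F3 through C4 as a Michael donor, and protonation of the enolate would give the trans ketone 16.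

2. Step 1. Alkenyl transfer from titanium to rhodium may be slow, so that uncatalysed background addition erodes the enantiomeric purity, or O-silylation of the titanium enolate may be incomplete. The fallback gives up asymmetric catalysis for a racemic union and a separation; it sets out from 1 and 2 and comes back at 16. Ligand-free copper-catalysed conjugate addition with in-situ silylation (CuBr·SMe2 5 mol%, Et3SiCl, THF, −78 °C) would give racemic triethyl{[3-(prop-1-en-2-yl)cyclopent-1-en-1-yl]oxy}silane F4. Step 5 run on it would give the racemic silyl ketal cycloadduct F5 and then the racemic trans ketone F6, whose enantiomers would be separated by chromatography on a chiral stationary phase to give 16.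

3. Step 6. The basic reagent may enolise the α-branched ketone instead of adding to it, or the facial selectivity may be poor. The fallback lets the ring fusion decide the carbinol configuration; it sets out from 15 (step 5 stopped before the fluoride treatment) and comes back at 18. Me3Al (CH2Cl2, −78 → 0 °C) would exchange the silyloxy group for methyl through the ring oxocarbenium ion to give (1R,3aR,9aS)-8-hydroxy-3a-methyl-5,5-bis(3-methylbut-2-en-1-yl)-7-(2-methylpropanoyl)-1-(prop-1-en-2-yl)-1,2,3,3a,9,9a-hexahydrocyclopenta[b]chromen-6(5H)-one F7, in which the cis ring fusion forces methyl onto the required face. LiOH (THF/H2O, 50 °C) would then open the vinylogous ester at the ring carbon, with the C2'–O bond and its configuration kept, to give 18.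

**Further compounds**
F1 | step 5 | (2R,3R)-2-[(dimethylamino)methyl]-3-(prop-1-en-2-yl)cyclopentan-1-one | C=C(C)[C@@H]1CCC(=O)[C@H]1CN(C)C
F2 | step 5 | N,N,N-trimethyl-1-[(1R,5R)-2-oxo-5-(prop-1-en-2-yl)cyclopentyl]methanaminium iodide | C=C(C)[C@@H]1CCC(=O)[C@H]1C[N+](C)(C)C.[I-]
F3 | step 5 | (3S)-2-methylidene-3-(prop-1-en-2-yl)cyclopentan-1-one | C=C(C)[C@@H]1CCC(=O)C1=C
F4 | step 1 | racemic triethyl{[3-(prop-1-en-2-yl)cyclopent-1-en-1-yl]oxy}silane (1:1 mixture of 5 and its enantiomer) | C=C(C)[C@@H]1CCC(O[Si](CC)(CC)CC)=C1.C=C(C)[C@H]1CCC(O[Si](CC)(CC)CC)=C1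
F5 | step 1 | racemic silyl ketal cycloadduct (1:1 mixture of 15 and its enantiomer) | C=C(C)[C@@H]1CC[C@@]2(O[Si](CC)(CC)CC)OC3=C(C[C@@H]12)C(O)=C(C(=O)C(C)C)C(=O)C3(CC=C(C)C)CC=C(C)C.C=C(C)[C@H]1CC[C@]2(O[Si](CC)(CC)CC)OC3=C(C[C@H]12)C(O)=C(C(=O)C(C)C)C(=O)C3(CC=C(C)C)CC=C(C)C
F6 | step 1 | racemic trans ketone (1:1 mixture of 16 and its enantiomer) | C=C(C)[C@@H]1CCC(=O)[C@H]1CC1=C(O)C(CC=C(C)C)(CC=C(C)C)C(=O)C(C(=O)C(C)C)=C1O.C=C(C)[C@H]1CCC(=O)[C@@H]1CC1=C(O)C(CC=C(C)C)(CC=C(C)C)C(=O)C(C(=O)C(C)C)=C1O
F7 | step 6 | (1R,3aR,9aS)-8-hydroxy-3a-methyl-5,5-bis(3-methylbut-2-en-1-yl)-7-(2-methylpropanoyl)-1-(prop-1-en-2-yl)-1,2,3,3a,9,9a-hexahydrocyclopenta[b]chromen-6(5H)-one | C=C(C)[C@@H]1CC[C@@]2(C)OC3=C(C[C@@H]12)C(O)=C(C(=O)C(C)C)C(=O)C3(CC=C(C)C)CC=C(C)C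
A1 | direct plan | (4R)-limonene 1,2-oxide, (4R)-1-methyl-4-(prop-1-en-2-yl)-7-oxabicyclo[4.1.0]heptane | CC12OC1C[C@@H](CC2)C(=C)C
A2 | direct plan | (3R)-6-oxo-3-(prop-1-en-2-yl)heptanoic acid | OC(=O)C[C@@H](CCC(C)=O)C(C)=C
A3 | direct plan | (1S,2R,5R)-5-methyl-2-(prop-1-en-2-yl)-6-oxabicyclo[3.2.0]heptan-7-one | C=C(C)[C@@H]1CC[C@@]2(C)OC(=O)[C@@H]12
A4 | direct plan | (1S,2R,5R)-2-hydroxy-2-methyl-5-(prop-1-en-2-yl)cyclopentane-1-carbaldehyde | C=C(C)[C@@H]1CC[C@@](C)(O)[C@H]1C=O
A5 | direct plan | 3,5-dihydroxy-6,6-bis(3-methylbut-2-en-1-yl)-2-(2-methylpropanoyl)cyclohexa-2,4-dien-1-one | CC(C)C(=O)C1=C(O)C=C(O)C(CC=C(C)C)(CC=C(C)C)C1=O
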